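## Retrosynthetic overview

- Last operation: removal of the two silyl ethers from the fully assembled bis-silyl lactone.
- Key disconnection: the C6–C7 bond. A light-driven, chromium-catalysed Barbier-type closure of an enal onto a (Z)-2-(bromomethyl)enoate forms the ten-membered carbocycle (ring A) and, by closure of the C6 alkoxide onto the ester, the α-methylene-γ-lactone (ring B) in one operation.
- The bromomethyl enoate comes from a Morita–Baylis–Hillman reaction at the C7 aldehyde; the C4=C5 enal comes from a syn-hydroalkylation of a silyloxy ynoate by a C3 alkylborane (C3–C4 bond).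
- The C7–C10/C1–C2 chain comes from ozonolytic opening, with differentiated termini, of a bridged lactone made by iodolactonisation of (R)-cyclohex-3-ene-1-carboxylic acid. C10 is bought and C8 is relayed from it.
- Ring order: temporary bridged γ-lactone (formed first, opened and later reduced), then rings A and B together in the key step.

Assumption: carbons carry germacrane-style labels (ring C1–C10, lactone carbons C11–C13, hydroxymethyl carbons C14 on C10 and C15 on C4); the target is then 6S,7S,8R,10R with C15 cis to C6 across C4=C5.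

## Route

Step 1
Reactants: 1 (R)-cyclohex-3-ene-1-carboxylic acid
Product: 2 (1R,4R,5R)-4-iodo-6-oxabicyclo[3.2.1]octan-7-one
Conditions: I2, NaHCO3, CH2Cl2/H2O, 0 °C → rt, dark
Reagents that add atoms: iodine, II
Why: Iodolactonisation: the carboxylate opens the iodonium ion intramolecularly, so the new C8–O bond can only form cis to the carboxyl carbon on C10 (the bought centre fixes C8 as R), with iodine trans on C7.

Step 2
Reactants: 2 (1R,4R,5R)-4-iodo-6-oxabicyclo[3.2.1]octan-7-one
Product: 3 (1R,5R)-6-oxabicyclo[3.2.1]oct-3-en-7-one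
Conditions: DBU, toluene, 110 °C
Reagents that add atoms: none
Why: E2 dehydroiodination: the only hydrogen anti-periplanar to iodine lies on the methylene away from the bridgehead, so the alkene forms between C7 and C2 and leaves C8 and C10 untouched.

Step 3
Reactants: 3 (1R,5R)-6-oxabicyclo[3.2.1]oct-3-en-7-one
Product: 6 (3S,5R)-5-(dimethoxymethyl)-3-(2-oxoethyl)oxolan-2-one (3,5-cis), via hydroperoxy aldehyde 4 (not isolated), via hydroperoxy acetal 5 (not isolated)
Conditions: O3, CH2Cl2/MeOH, −78 °C; TsOH·H2O (cat.), −78 °C → rt; NaHCO3; Me2S, rt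
Reagents that add atoms: ozone, [O-][O+]=O; methanol, CO
Why: Unsymmetrical Criegee ozonolysis with terminus differentiation: the primary ozonide cleaves with the carbonyl oxide on C2, away from the electron-withdrawing allylic lactone oxygen, so methanol traps C2 as the methoxy hydroperoxide (reduced to the aldehyde by Me2S) while the free C7 aldehyde is acetalised under acid; no stereocentre is touched.

Step 4
Reactants: 6 (3S,5R)-5-(dimethoxymethyl)-3-(2-oxoethyl)oxolan-2-one
Product: 7 (3R,5R)-5-(dimethoxymethyl)-3-(prop-2-en-1-yl)oxolan-2-one (3,5-cis)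
Conditions: Ph3PCH3Br, KN(SiMe3)2, THF, 0 °C; then 6, −78 → 0 °C
Reagents that add atoms: methyltriphenylphosphonium bromide, C[P+](c1ccccc1)(c1ccccc1)c1ccccc1.[Br-]
Why: Wittig methylenation: the aldehyde is olefinated at low temperature far faster than the ylide can enolise the lactone, which installs C3 as a terminal alkene without epimerising C10.

Step 5
Reactants: 8 methyl 4-hydroxybut-2-ynoate
Product: 9 methyl 4-[(tert-butyldiphenylsilyl)oxy]but-2-ynoate
Conditions: TBDPSCl, imidazole, CH2Cl2, 0 °C → rt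
Reagents that add atoms: tert-butyl(chloro)diphenylsilane, CC(C)(C)[Si](Cl)(c1ccccc1)c1ccccc1
Why: Standard silyl ether formation on a primary propargylic alcohol; the acid-stable silyl group blocks C15–OH so that the later cis-hydroxy enal cannot close to a lactol.

Step 6
Reactants: 7 (3R,5R)-5-(dimethoxymethyl)-3-(prop-2-en-1-yl)oxolan-2-one; 9 methyl 4-[(tert-butyldiphenylsilyl)oxy]but-2-ynoate
Product: 11 methyl (2Z)-3-{[(tert-butyldiphenylsilyl)oxy]methyl}-6-[(3R,5R)-5-(dimethoxymethyl)-2-oxooxolan-3-yl]hex-2-enoate, via alkylborane 10 (not isolated)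
Conditions: 9-BBN-H, THF, 0 °C → rt; then 9, CuOAc (5 mol %), P(OPh)3 (10 mol %), KOt-Bu (10 mol %), t-BuOH, 1,4-dioxane, 40 °C
Reagents that add atoms: none
Why: Anti-Markovnikov hydroboration followed by copper-catalysed conjugate addition of the B-alkyl-9-BBN to the ynoate (syn carbocupration, then protonation with retention): C3 and H add to the same side, so the chain ends trans to the ester and the silyloxymethyl group cis to it, which is the C4=C5 geometry of the target.

Step 7
Reactants: 11 methyl (2Z)-3-{[(tert-butyldiphenylsilyl)oxy]methyl}-6-[(3R,5R)-5-(dimethoxymethyl)-2-oxooxolan-3-yl]hex-2-enoate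
Product: 12 (2Z,7R,9R)-3-{[(tert-butyldiphenylsilyl)oxy]methyl}-7-(hydroxymethyl)-10,10-dimethoxydec-2-ene-1,9-diol
Conditions: i-Bu2AlH (7 equiv), CH2Cl2, −78 → 0 °C; aq. KNaC4H4O6
Reagents that add atoms: none
Why: Hydride 1,2-reduction takes the lactone to the C8/C14 diol and the enoate to the C6 allylic alcohol in one operation; acetal, silyl ether, alkene geometry and both stereocentres are inert (C10 is no longer epimerisable afterwards).

Step 8
Reactants: 12 (2Z,7R,9R)-3-{[(tert-butyldiphenylsilyl)oxy]methyl}-7-(hydroxymethyl)-10,10-dimethoxydec-2-ene-1,9-diol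
Product: 13 (2Z,7R,9R)-3-{[(tert-butyldiphenylsilyl)oxy]methyl}-9-hydroxy-7-(hydroxymethyl)-10,10-dimethoxydec-2-enal
Conditions: MnO2 (20 equiv), CH2Cl2, rt
Reagents that add atoms: none
Why: Chemoselective allylic oxidation: MnO2 oxidises only the allylic C6 alcohol, leaves the saturated primary and secondary alcohols alone and keeps the alkene geometry.

Step 9
Reactants: 13 (2Z,7R,9R)-3-{[(tert-butyldiphenylsilyl)oxy]methyl}-9-hydroxy-7-(hydroxymethyl)-10,10-dimethoxydec-2-enal
Product: 14 (2Z,7R,9R)-3,7-bis{[(tert-butyldiphenylsilyl)oxy]methyl}-9-hydroxy-10,10-dimethoxydec-2-enal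
Conditions: TBDPSCl (1.05 equiv), imidazole, DMF, 0 °C
Reagents that add atoms: tert-butyl(chloro)diphenylsilane, CC(C)(C)[Si](Cl)(c1ccccc1)c1ccccc1
Why: Selective silylation: the bulky silyl chloride takes the primary C14 alcohol and leaves the hindered secondary C8 alcohol next to the acetal free.

Step 10
Reactants: 14 (2Z,7R,9R)-3,7-bis{[(tert-butyldiphenylsilyl)oxy]methyl}-9-hydroxy-10,10-dimethoxydec-2-enal
Product: 15 (2R,4R,8Z)-4,8-bis{[(tert-butyldiphenylsilyl)oxy]methyl}-1,1-dimethoxy-10-oxodec-8-en-2-yl 2-methylprop-2-enoate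
Conditions: methacryloyl chloride, Et3N, DMAP (cat.), CH2Cl2, 0 °C → rt
Reagents that add atoms: 2-methylprop-2-enoyl chloride, CC(=C)C(Cl)=O
Why: DMAP-catalysed acylation of the only free hydroxyl installs the final C8 ester with retention (the C–O bond is not broken); the ester later blocks C8–O from competing in the lactonisation.

Step 11
Reactants: 15 (2R,4R,8Z)-4,8-bis{[(tert-butyldiphenylsilyl)oxy]methyl}-1,1-dimethoxy-10-oxodec-8-en-2-yl 2-methylprop-2-enoate
Product: 16 (2R,4R,8Z)-4,8-bis{[(tert-butyldiphenylsilyl)oxy]methyl}-1,10-dioxodec-8-en-2-yl 2-methylprop-2-enoate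
Conditions: TFA/H2O (9:1), CH2Cl2, 0 °C
Reagents that add atoms: water, O
Why: Acid-catalysed acetal hydrolysis frees the C7 aldehyde; the silyl ethers and both esters tolerate brief aqueous TFA.

Step 12
Reactants: 16 (2R,4R,8Z)-4,8-bis{[(tert-butyldiphenylsilyl)oxy]methyl}-1,10-dioxodec-8-en-2-yl 2-methylprop-2-enoate; 17 methyl acrylate
Product: 18 methyl (4R,6R,10Z)-6,10-bis{[(tert-butyldiphenylsilyl)oxy]methyl}-3-hydroxy-2-methylidene-4-[(2-methylprop-2-enoyl)oxy]-12-oxododec-10-enoate (both C3 epimers)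
Conditions: DABCO (0.5 equiv), MeOH (2 equiv), 17 (10 equiv, neat), rt
Reagents that add atoms: none
Why: Morita–Baylis–Hillman reaction: the amine–acrylate zwitterion adds to the strongly electrophilic α-acyloxy aldehyde (C7) and not to the β,β-disubstituted enal; the new carbinol centre is formed as a mixture that is erased in the next step.

Step 13
Reactants: 18 methyl (4R,6R,10Z)-6,10-bis{[(tert-butyldiphenylsilyl)oxy]methyl}-3-hydroxy-2-methylidene-4-[(2-methylprop-2-enoyl)oxy]-12-oxododec-10-enoate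
Product: 19 methyl (2Z,4R,6R,10Z)-2-(bromomethyl)-6,10-bis{[(tert-butyldiphenylsilyl)oxy]methyl}-4-[(2-methylprop-2-enoyl)oxy]-12-oxododeca-2,10-dienoate
Conditions: NBS, Me2S, CH2Cl2, 0 °C → rt
Reagents that add atoms: N-bromosuccinimide, O=C1CCC(=O)N1Br
Why: Corey–Kim-type activation of the allylic alcohol followed by SN2' attack of bromide (allylic transposition) gives the conjugated (Z)-2-(bromomethyl)enoate, the thermodynamic isomer with C8 cis to CH2Br; C7 becomes sp2 and C8 is untouched.

Step 14
Reactants: 19 methyl (2Z,4R,6R,10Z)-2-(bromomethyl)-6,10-bis{[(tert-butyldiphenylsilyl)oxy]methyl}-4-[(2-methylprop-2-enoyl)oxy]-12-oxododeca-2,10-dienoate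
Product: 21 (3aS,4R,6R,10Z,11aS)-6,10-bis{[(tert-butyldiphenylsilyl)oxy]methyl}-3-methylidene-2-oxo-2,3,3a,4,5,6,7,8,9,11a-decahydrocyclodeca[b]furan-4-yl 2-methylprop-2-enoate, via hydroxy ester 20 (not isolated)
Conditions: CrCl2 (10 mol %), 4CzIPN (2 mol %), Hantzsch ester (1.5 equiv), 2,6-lutidine (2 equiv), DMF, 1 mM (syringe pump), 450 nm LEDs, rt; then PPTS (cat.), CH2Cl2, rt
Reagents that add atoms: none
Why: Proposed new method: a light-driven, chromium-catalytic Barbier macrocyclisation with tandem lactonisation — excited 4CzIPN is quenched by the Hantzsch ester, the reduced dye returns trivalent chromium to divalent chromium, which converts the allylic bromide into a σ-allyl trivalent chromium species that adds through its γ-carbon (C7) to the C6 aldehyde in a six-membered chair transition state, and the C6 alkoxide closes onto the methyl ester; allylic 1,3-strain holds H8 in the alkene plane, so the tether (through C9) delivers the aldehyde to the face anti to the C8 ester oxygen (7S), and the equilibrated σ-allyl with the enal residue and C8 both equatorial gives the 6,7-anti adduct (6S, trans-fused lactone); the closest known reactions are the intermolecular photoredox/chromium dual-catalysed allylation of aldehydes (Nozaki–Hiyama–Kishi type) and the stoichiometric CrCl2 Barbier ring closures of germacranolides, neither shown as a catalytic light-driven ten-membered ring closure.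

Step 15
Reactants: 21 (3aS,4R,6R,10Z,11aS)-6,10-bis{[(tert-butyldiphenylsilyl)oxy]methyl}-3-methylidene-2-oxo-2,3,3a,4,5,6,7,8,9,11a-decahydrocyclodeca[b]furan-4-yl 2-methylprop-2-enoate
Product: 22 (3aS,4R,6R,10Z,11aS)-6,10-bis(hydroxymethyl)-3-methylidene-2-oxo-2,3,3a,4,5,6,7,8,9,11a-decahydrocyclodeca[b]furan-4-yl 2-methylprop-2-enoate
Conditions: HF·pyridine, THF/pyridine, 0 °C → rt
Reagents that add atoms: none
Why: Fluoride-mediated desilylation under buffered, non-basic conditions frees both primary alcohols without touching the methacrylate, the α-methylene lactone or any stereocentre.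

## Compound list

1 | (R)-cyclohex-3-ene-1-carboxylic acid | O=C(O)[C@H]1CC=CCC1 | starting material
2 | (1R,4R,5R)-4-iodo-6-oxabicyclo[3.2.1]octan-7-one | O=C1O[C@@H]2C[C@H]1CC[C@H]2I | intermediate
3 | (1R,5R)-6-oxabicyclo[3.2.1]oct-3-en-7-one | O=C1O[C@@H]2C[C@H]1CC=C2 | intermediate
4 | (2R,4S)-4-(2-hydroperoxy-2-methoxyethyl)-5-oxooxolane-2-carbaldehyde (2,4-cis; epimers at the peroxy carbon) | O=C1O[C@@H](C=O)C[C@H]1CC(OC)OO | intermediate (not isolated)
5 | (3S,5R)-5-(dimethoxymethyl)-3-(2-hydroperoxy-2-methoxyethyl)oxolan-2-one (3,5-cis; epimers at the peroxy carbon) | O=C1O[C@@H](C(OC)OC)C[C@H]1CC(OC)OO | intermediate (not isolated)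
6 | (3S,5R)-5-(dimethoxymethyl)-3-(2-oxoethyl)oxolan-2-one (3,5-cis) | O=C1O[C@@H](C(OC)OC)C[C@H]1CC=O | intermediate
7 | (3R,5R)-5-(dimethoxymethyl)-3-(prop-2-en-1-yl)oxolan-2-one (3,5-cis) | O=C1O[C@@H](C(OC)OC)C[C@H]1CC=C | intermediate
8 | methyl 4-hydroxybut-2-ynoate | COC(=O)C#CCO | starting material
9 | methyl 4-[(tert-butyldiphenylsilyl)oxy]but-2-ynoate | COC(=O)C#CCO[Si](c1ccccc1)(c1ccccc1)C(C)(C)C | intermediate
10 | (3R,5R)-3-[3-(9-borabicyclo[3.3.1]nonan-9-yl)propyl]-5-(dimethoxymethyl)oxolan-2-one | O=C1O[C@@H](C(OC)OC)C[C@H]1CCCB1C2CCCC1CCC2 | intermediate (not isolated)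
11 | methyl (2Z)-3-{[(tert-butyldiphenylsilyl)oxy]methyl}-6-[(3R,5R)-5-(dimethoxymethyl)-2-oxooxolan-3-yl]hex-2-enoate | O=C1O[C@@H](C(OC)OC)C[C@H]1CCC/C(CO[Si](c1ccccc1)(c1ccccc1)C(C)(C)C)=C/C(=O)OC | intermediate
12 | (2Z,7R,9R)-3-{[(tert-butyldiphenylsilyl)oxy]methyl}-7-(hydroxymethyl)-10,10-dimethoxydec-2-ene-1,9-diol | COC(OC)[C@H](O)C[C@H](CO)CCC/C(CO[Si](c1ccccc1)(c1ccccc1)C(C)(C)C)=C/CO | intermediate
13 | (2Z,7R,9R)-3-{[(tert-butyldiphenylsilyl)oxy]methyl}-9-hydroxy-7-(hydroxymethyl)-10,10-dimethoxydec-2-enal | COC(OC)[C@H](O)C[C@H](CO)CCC/C(CO[Si](c1ccccc1)(c1ccccc1)C(C)(C)C)=C/C=O | intermediate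
14 | (2Z,7R,9R)-3,7-bis{[(tert-butyldiphenylsilyl)oxy]methyl}-9-hydroxy-10,10-dimethoxydec-2-enal | COC(OC)[C@H](O)C[C@H](CO[Si](c1ccccc1)(c1ccccc1)C(C)(C)C)CCC/C(CO[Si](c1ccccc1)(c1ccccc1)C(C)(C)C)=C/C=O | intermediate
15 | (2R,4R,8Z)-4,8-bis{[(tert-butyldiphenylsilyl)oxy]methyl}-1,1-dimethoxy-10-oxodec-8-en-2-yl 2-methylprop-2-enoate | COC(OC)[C@H](OC(=O)C(C)=C)C[C@H](CO[Si](c1ccccc1)(c1ccccc1)C(C)(C)C)CCC/C(CO[Si](c1ccccc1)(c1ccccc1)C(C)(C)C)=C/C=O | intermediate
16 | (2R,4R,8Z)-4,8-bis{[(tert-butyldiphenylsilyl)oxy]methyl}-1,10-dioxodec-8-en-2-yl 2-methylprop-2-enoate | O=C[C@H](OC(=O)C(C)=C)C[C@H](CO[Si](c1ccccc1)(c1ccccc1)C(C)(C)C)CCC/C(CO[Si](c1ccccc1)(c1ccccc1)C(C)(C)C)=C/C=O | intermediate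
17 | methyl acrylate (methyl prop-2-enoate) | C=CC(=O)OC | starting material
18 | methyl (4R,6R,10Z)-6,10-bis{[(tert-butyldiphenylsilyl)oxy]methyl}-3-hydroxy-2-methylidene-4-[(2-methylprop-2-enoyl)oxy]-12-oxododec-10-enoate (both C3 epimers) | COC(=O)C(=C)C(O)[C@H](OC(=O)C(C)=C)C[C@H](CO[Si](c1ccccc1)(c1ccccc1)C(C)(C)C)CCC/C(CO[Si](c1ccccc1)(c1ccccc1)C(C)(C)C)=C/C=O | intermediate
19 | methyl (2Z,4R,6R,10Z)-2-(bromomethyl)-6,10-bis{[(tert-butyldiphenylsilyl)oxy]methyl}-4-[(2-methylprop-2-enoyl)oxy]-12-oxododeca-2,10-dienoate | COC(=O)/C(CBr)=C/[C@H](OC(=O)C(C)=C)C[C@H](CO[Si](c1ccccc1)(c1ccccc1)C(C)(C)C)CCC/C(CO[Si](c1ccccc1)(c1ccccc1)C(C)(C)C)=C/C=O | intermediate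
20 | methyl 2-[(1R,2S,3Z,8R,10R)-4,8-bis{[(tert-butyldiphenylsilyl)oxy]methyl}-2-hydroxy-10-[(2-methylprop-2-enoyl)oxy]cyclodec-3-en-1-yl]prop-2-enoate (held in the flask as its trivalent chromium alkoxide) | C=C(C)C(=O)O[C@@H]1C[C@H](CO[Si](c2ccccc2)(c2ccccc2)C(C)(C)C)CCC/C(CO[Si](c2ccccc2)(c2ccccc2)C(C)(C)C)=C/[C@H](O)[C@H]1C(=C)C(=O)OC | intermediate (not isolated)
21 | (3aS,4R,6R,10Z,11aS)-6,10-bis{[(tert-butyldiphenylsilyl)oxy]methyl}-3-methylidene-2-oxo-2,3,3a,4,5,6,7,8,9,11a-decahydrocyclodeca[b]furan-4-yl 2-methylprop-2-enoate | C=C(C)C(=O)O[C@@H]1C[C@H](CO[Si](c3ccccc3)(c3ccccc3)C(C)(C)C)CCC/C(CO[Si](c3ccccc3)(c3ccccc3)C(C)(C)C)=C/[C@@H]2OC(=O)C(=C)[C@H]21 | intermediate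
22 | (3aS,4R,6R,10Z,11aS)-6,10-bis(hydroxymethyl)-3-methylidene-2-oxo-2,3,3a,4,5,6,7,8,9,11a-decahydrocyclodeca[b]furan-4-yl 2-methylprop-2-enoate | C=C(C)C(=O)O[C@@H]1C[C@H](CO)CCC/C(CO)=C/[C@@H]2OC(=O)C(=C)[C@H]21 | target

## Step count and risks

Total step count: 15. Longest linear sequence: 14 (steps 1–4 and 6–15, from 1 to 22).

**Most likely to fail, first: step 14 (the proposed ring closure).** Chromium turnover may stall, the bromide may simply be reduced, oligomers may form, or the 6,7-anti/7S selectivity may not be as predicted. The fallback leaves photocatalysis for the known thermal, stoichiometric organochromium Barbier closure used for germacranolide rings. It sets out from bromide 19, which is added by syringe pump to CrCl2 (6 equiv) in degassed THF/DMF at rt (final 1 mM). The allylchromium adds to the C6 aldehyde to give the same hydroxy ester 20, which is lactonised with PPTS. The fallback comes back to the route at 21 and makes no new compound (F0).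

**Second: step 12 (Morita–Baylis–Hillman reaction on dialdehyde 16).** The amine may epimerise C8 of the α-acyloxy aldehyde over the long reaction time, or the enal may interfere. The fallback replaces amine catalysis by 1,2-addition of a preformed vinylmetal. Methyl propiolate is hydroaluminated with i-Bu2AlH in the presence of N-methylmorpholine N-oxide (THF, 0 °C) to give the α-(methoxycarbonyl)vinyl aluminium reagent, which is added to 16 at −78 °C. It reacts with the more electrophilic α-acyloxy aldehyde under non-basic conditions, although selectivity over the enal is not guaranteed. The fallback sets out from 16, comes back at 18 and makes no new compound (F0).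

**Third: step 6 (copper-catalysed syn-hydroalkylation of ynoate 9).** The catalytic base could epimerise C10 of the lactone, or the addition could be sluggish with the silyloxy ynoate. The fallback builds the C3–C4 bond by a stereoretentive palladium cross-coupling with a preformed vinyl iodide:

- Ynoate 9 is treated with Bu3SnLi/CuBr·SMe2 in THF/MeOH at −78 °C (syn stannylcupration) to give methyl (2E)-4-[(tert-butyldiphenylsilyl)oxy]-3-(tributylstannyl)but-2-enoate F1.
- Iodine in CH2Cl2 at 0 °C converts it with retention into methyl (2E)-3-iodo-4-[(tert-butyldiphenylsilyl)oxy]but-2-enoate F2.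
- Alkylborane 10 (from 7 and 9-BBN-H as in the route) is coupled with F2 in a B-alkyl Suzuki–Miyaura reaction (PdCl2(dppf), aq. K3PO4, THF/DMF, rt), which places the chain trans to the ester.

The fallback sets out from 7 and 9 and comes back to the route at 11.

## Further compounds

F0 | step 14 | none | none
F0 | step 12 | none | none
F1 | step 6 | methyl (2E)-4-[(tert-butyldiphenylsilyl)oxy]-3-(tributylstannyl)but-2-enoate | COC(=O)/C=C(/[Sn](CCCC)(CCCC)CCCC)CO[Si](c1ccccc1)(c1ccccc1)C(C)(C)C
F2 | step 6 | methyl (2E)-3-iodo-4-[(tert-butyldiphenylsilyl)oxy]but-2-enoate | COC(=O)/C=C(/I)CO[Si](c1ccccc1)(c1ccccc1)C(C)(C)C
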